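The saturated C19 chain hides an alkene: the C2–C3 bond of the nonadecyl group (O–C1H2–C2H2–C3H2) is disconnected as a C2=C3 double bond allylic to the ester oxygen. The key step is a ruthenium-catalysed cross-metathesis of allyl 3-(4-hydroxyphenyl)propanoate, which carries O–C1–C2 and the complete phloretate with its free phenol on the benzene ring, with 1-octadecene, which carries C3–C19. Ethene is lost, the two halves are welded at C2=C3, and the same ruthenium charge, placed under hydrogen, saturates the new alkene in the pot, so that one operation delivers the target. The precursor is the allyl ester from Fischer esterification of phloretic acid.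

Key step: step 2

Remark: the target has no stereocentre, so the E/Z mixture of the metathesis intermediate converges on one product and nothing has to be controlled.

Step 1
Reactants: 1 3-(4-hydroxyphenyl)propanoic acid (phloretic acid); 2 prop-2-en-1-ol (allyl alcohol)
Product: 3 prop-2-en-1-yl 3-(4-hydroxyphenyl)propanoate (allyl phloretate)
Conditions: 2 (10 equiv), p-TsOH·H2O (5 mol%), toluene, reflux, Dean–Stark
Reagents that add atoms: none
Why: Fischer esterification, driven by excess alcohol and azeotropic removal of water, should acylate only the aliphatic alcohol, because the phenol is too weak a nucleophile under acid catalysis to need protection.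

Step 2
Reactants: 3 prop-2-en-1-yl 3-(4-hydroxyphenyl)propanoate; 4 octadec-1-ene (3 equiv)
Product: 6 nonadecyl 3-(4-hydroxyphenyl)propanoate (target), via nonadec-2-enyl ester 5 (not isolated)
Conditions: Grubbs II (5 mol%), ClCH2CH2Cl, 45 °C, Ar sweep; then H2 (7 bar), 70 °C, same pot
Reagents that add atoms: none
Why: By the Chauvin mechanism the ruthenium alkylidene of the second-generation Grubbs catalyst should engage both terminal alkenes through [2+2]/retro-[2+2] ruthenacyclobutane sequences, extrude ethene and leave the C2=C3 alkene 5, after which the same ruthenium, converted under H2 into a Ru–H species, should hydrogenate 5 to 6. The closest known reaction types are olefin cross-metathesis of an allylic ester with a terminal alkene and tandem metathesis–hydrogenation with a single ruthenium charge. No ring is closed and no stereocentre is formed, and the E/Z geometry of 5 is erased by the hydrogenation. The step needs cross- over homo-coupling selectivity, which the excess of 4 and the removal of ethene should secure, since the homodimer tetratriacont-17-ene and the but-2-ene-1,4-diyl diester from 3 can both re-enter productive metathesis. It also needs chemoselective reduction: the Ru–H catalyst should saturate only the C=C bond, leave ester, phenol and arene untouched and avoid the allylic C–O hydrogenolysis that Pd/C could cause, while any double-bond migration after the metathesis stage converges on the same saturated product.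

Compound list
1 | 3-(4-hydroxyphenyl)propanoic acid (phloretic acid) | O=C(O)CCc1ccc(O)cc1 | starting material
2 | prop-2-en-1-ol (allyl alcohol) | C=CCO | starting material
3 | prop-2-en-1-yl 3-(4-hydroxyphenyl)propanoate | C=CCOC(=O)CCc1ccc(O)cc1 | intermediate
4 | octadec-1-ene | CCCCCCCCCCCCCCCCC=C | starting material
5 | (E)-nonadec-2-en-1-yl 3-(4-hydroxyphenyl)propanoate (expected major isomer of an E/Z mixture, not isolated) | CCCCCCCCCCCCCCCC/C=C/COC(=O)CCc1ccc(O)cc1 | intermediate
6 | nonadecyl 3-(4-hydroxyphenyl)propanoate | CCCCCCCCCCCCCCCCCCCOC(=O)CCc1ccc(O)cc1 | target

Total step count: 2
Longest linear sequence: 2

Steps most likely to fail (the route has only two steps, so both are ranked):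

1. Step 2. Three processes could spoil it. Statistical homodimerisation could consume 3. Ruthenium-hydride double-bond migration before the metathesis is complete would give chain-length homologues that cannot be separated from the target. The ruthenium residue might also hydrogenate incompletely. The fallback gives up metathesis and forms the same C2–C3 bond by a copper-catalysed epoxide opening. It sets out from compound 1 and comes back to the route at compound 6. Purchased 1-bromoheptadecane (CCCCCCCCCCCCCCCCCBr) would be converted with magnesium in THF into heptadecylmagnesium bromide F1. With CuI (10 mol%) in THF at −30 to 0 °C, F1 would open oxirane (C1CO1) at carbon to give bromomagnesium nonadecan-1-olate F2. Aqueous NH4Cl work-up would give nonadecan-1-ol F3. Fischer esterification of F3 with 1 (p-TsOH cat., toluene, reflux, Dean–Stark) would then give 6, again without touching the phenol.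

2. Step 1. The esterification equilibrium could stall, or hot acid could divert allyl alcohol into ether formation or allylation of the electron-rich phenol ring. The fallback switches from acyl substitution to SN2 alkylation of the carboxylate. It sets out from compound 1 and comes back at compound 3. Compound 1 would be treated with allyl bromide (C=CCBr) and KHCO3 in DMF at room temperature; bicarbonate should deprotonate only the carboxylic acid, so O-allylation of the phenol is not expected. This fallback makes no new compound (F0).

Further compounds
F0 | step 1 | none | none
F1 | step 2 | heptadecylmagnesium bromide | CCCCCCCCCCCCCCCCC[Mg]Br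
F2 | step 2 | bromomagnesium nonadecan-1-olate | CCCCCCCCCCCCCCCCCCCO[Mg]Br
F3 | step 2 | nonadecan-1-ol | CCCCCCCCCCCCCCCCCCCO
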